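The constants come from no measurement.

I began from late times, where target is a passing stage, consumed with by-product to give side product, and asked how far along that road each flask stands when it is read.

    substrate + coupling partner → intermediate + by-product (k1 = 0.0023 L mol⁻¹ s⁻¹)
    intermediate → target (k2 = 9.2 × 10⁻⁴ s⁻¹)
    target + by-product → side product (k3 = 0.0030 L mol⁻¹ s⁻¹)
- Thursday's: substrate 0.25 M; coupling partner 0.120 M; time 25 min
- Sunday's: substrate 0.25 M; coupling partner 0.150 M; time 25 min
* which of the two there is more of at the end, Thursday's (side product / target)
* which of the two there is more of at the end, Sunday's (side product / target)
* target at the end, in percent of the substrate charged, Thursday's
* target at the end, in percent of the substrate charged, Sunday's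

First I asked how much substrate had been turned over. On Thursday's, the half-life of substrate by the first step, with coupling partner held at its charge, is 42 min, longer than the 25 min run, so I expected that step to be still running at the reading. The second-order law, with both reactants falling together, gave a turnover x of 0.0625 M on Thursday's and 0.0761 M on Sunday's.

Next I asked how much of x had got past the intermediate. The run lasts twice the intermediate's half-life of 13 min, but material entering late has had less time, as in the lag of a coupled assay. With τ the second step's rate constant times the time, 1.38 here, a steady feed gives one minus (one minus e^−τ)/τ, or 45.8 %. I called this φ, the passage fraction: the share of the substrate turned over that has left the intermediate under that steady feed. Then φx over the substrate charge gave 11.4 % target on Thursday's and 13.9 % on Sunday's, before any loss to the third step.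

Last I asked whether the loss step could reverse the order. Taking target and by-product at their end values for the whole run, I put side product at 28.1 % of target on Thursday's and 34.2 % on Sunday's. So I expected target to lead on Thursday's and target on Sunday's.

The forecast named target on both days and gave 11.8 % (11.2 % to 12.4 %) on Thursday's and 14.1 % (13.4 % to 14.8 %) on Sunday's, higher than mine, holding the loss small because “target and by-product both build late”.

The simulation gave target at 11.9 % on Thursday's and 14.2 % on Sunday's, with side product at 1.08 % and 1.60 %. In Sunday's flask the first step ran with 70 % of the substrate and 49 % of the coupling partner's own charge remaining at the end, half its turnover done by 9.24 min, while the second step trailed, leaving 14.6 % as intermediate at the end, when target was made 4.38 times as fast as it was used up. On that flask's 30.4 % turned over, φ gives 13.9 % past the intermediate, and target and side product together stood at 15.8 %. Stopped at 10 min, the same flask has φ of 23.2 %, which on 16.2 % turned over gives 3.75 % past the intermediate, and it held 4.03 % as target and side product together.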